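**Retrosynthetic overview**
1. Target 18 comes from the bis(pent-1-enyl) depside 17 by one hydrogenation, which saturates two C=C bonds and cleaves two benzyl ethers and one benzyl ester.
2. 17 comes from divinyl depside 15 and (E)-oct-4-ene 16 by twofold cross-metathesis. The plan rests on the identical unbranched C5 chains at C6 of ring A and C6 of ring B, each ortho to the carbonyl-bearing C1, so the C1'=C2' bond of both chains is made in one operation from two aryl vinyl groups.
3. 15 comes from ring A acid 6 and ring B phenol 13 by forming the ester bond between the ring A carboxyl carbon and O4 of ring B.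
4. 6 and 13 come from aryl triflates 3 and 11 and potassium vinyltrifluoroborate 4; the triflates come from phloroglucinol carboxylates 1 and 7 by graded O-alkylation (free para OH first, hydrogen-bonded ortho OH last).
5. No ring is formed in the route; rings A and B are both bought as benzenoid starting materials.

Key step: step 12

Remark: ring B is started from the free acid 7 (sold as its monohydrate), so that the benzyl ester is set at the outset by carboxylate alkylation and no exchange of a hindered ester is needed later. The target has no stereocentre, and the alkene geometry of 17 is erased in step 13.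

**Route**

Step 1
Reactants: 1 methyl 2,4,6-trihydroxybenzoate
Product: 2 methyl 2,4-bis(benzyloxy)-6-hydroxybenzoate
Conditions: BnBr (2.1 equiv), K2CO3 (2.2 equiv), acetone, reflux
Reagents that add atoms: benzyl bromide, BrCc1ccccc1
Why: Williamson ether synthesis, in which the free 4-OH and one ortho OH are benzylated while the last ortho OH, locked in a hydrogen bond to the ester carbonyl, should stay untouched with two equivalents of halide.

Step 2
Reactants: 2 methyl 2,4-bis(benzyloxy)-6-hydroxybenzoate
Product: 3 methyl 2,4-bis(benzyloxy)-6-{[(trifluoromethyl)sulfonyl]oxy}benzoate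
Conditions: Tf2O, pyridine, CH2Cl2, 0 °C → rt
Reagents that add atoms: trifluoromethanesulfonic anhydride, O=S(=O)(OS(=O)(=O)C(F)(F)F)C(F)(F)F
Why: O-sulfonylation of the only remaining phenol with the strongly electrophilic anhydride, which overcomes the hydrogen bond and leaves benzyl ethers and the methyl ester alone.

Step 3
Reactants: 3 methyl 2,4-bis(benzyloxy)-6-{[(trifluoromethyl)sulfonyl]oxy}benzoate; 4 potassium vinyltrifluoroborate
Product: 5 methyl 2,4-bis(benzyloxy)-6-vinylbenzoate
Conditions: PdCl2(dppf)·CH2Cl2 (5 mol%), Et3N, n-PrOH, 90 °C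
Reagents that add atoms: potassium vinyltrifluoroborate (4), C=C[B-](F)(F)F.[K+]
Why: Suzuki–Miyaura coupling, in which the ortho ester activates the C–OTf bond for oxidative addition to zerovalent palladium and the trifluoroborate releases the vinylboron partner slowly, so that the vinyl group is transferred without Heck-type side reactions.

Step 4
Reactants: 5 methyl 2,4-bis(benzyloxy)-6-vinylbenzoate
Product: 6 2,4-bis(benzyloxy)-6-vinylbenzoic acid
Conditions: KOH (10 equiv), DMSO/H2O 4:1, 90 °C; then 1 M HCl, 0 °C
Reagents that add atoms: potassium hydroxide, [K+].[OH-]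
Why: Saponification of the di-ortho-substituted methyl ester, which needs hot concentrated hydroxide in a dipolar solvent; benzyl ethers and the styrene are stable to base and the acid is released by cold acidification.

Step 5
Reactants: 7 2,4,6-trihydroxybenzoic acid
Product: 8 benzyl 2,4,6-trihydroxybenzoate
Conditions: BnBr (1.05 equiv), KHCO3 (1.1 equiv), DMF, rt
Reagents that add atoms: benzyl bromide, BrCc1ccccc1
Why: Carboxylate O-alkylation (SN2), in which hydrogen carbonate deprotonates only the carboxylic acid, so that the ester forms while the three phenols stay free and the mild temperature avoids decarboxylation.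

Step 6
Reactants: 8 benzyl 2,4,6-trihydroxybenzoate
Product: 9 benzyl 2,6-dihydroxy-4-(methoxymethoxy)benzoate
Conditions: MOMCl (1.05 equiv), i-Pr2NEt, CH2Cl2, 0 °C
Reagents that add atoms: chloromethyl methyl ether, COCCl
Why: Selective O-alkylation to a methoxymethyl acetal at the 4-OH, the only phenol that is not hydrogen-bonded to the ester and the most acidic one, so one equivalent of the chloride should go there.

Step 7
Reactants: 9 benzyl 2,6-dihydroxy-4-(methoxymethoxy)benzoate
Product: 10 benzyl 2-hydroxy-6-methoxy-4-(methoxymethoxy)benzoate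
Conditions: MeI (1.1 equiv), K2CO3 (1.1 equiv), DMF, 0 °C → rt
Reagents that add atoms: iodomethane, CI
Why: Williamson methylation of one of two equivalent ortho phenols; after the first methylation the remaining OH is held in a strong hydrogen bond to the carbonyl and reacts far more slowly, so the reaction should stop at the monoether.

Step 8
Reactants: 10 benzyl 2-hydroxy-6-methoxy-4-(methoxymethoxy)benzoate
Product: 11 benzyl 2-methoxy-4-(methoxymethoxy)-6-{[(trifluoromethyl)sulfonyl]oxy}benzoate
Conditions: Tf2O, pyridine, CH2Cl2, 0 °C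
Reagents that add atoms: trifluoromethanesulfonic anhydride, O=S(=O)(OS(=O)(=O)C(F)(F)F)C(F)(F)F
Why: O-sulfonylation of the single free phenol; the acetal, the methyl ether and the benzyl ester tolerate the buffered, cold conditions.

Step 9
Reactants: 11 benzyl 2-methoxy-4-(methoxymethoxy)-6-{[(trifluoromethyl)sulfonyl]oxy}benzoate; 4 potassium vinyltrifluoroborate
Product: 12 benzyl 2-methoxy-4-(methoxymethoxy)-6-vinylbenzoate
Conditions: PdCl2(dppf)·CH2Cl2 (5 mol%), Et3N, n-PrOH, 90 °C
Reagents that add atoms: potassium vinyltrifluoroborate (4), C=C[B-](F)(F)F.[K+]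
Why: Suzuki–Miyaura coupling of an ester-activated aryl triflate as in step 3; the hindered benzyl ester and the acetal should survive the amine base in propanol.

Step 10
Reactants: 12 benzyl 2-methoxy-4-(methoxymethoxy)-6-vinylbenzoate
Product: 13 benzyl 4-hydroxy-2-methoxy-6-vinylbenzoate
Conditions: HCl (0.5 M), MeOH/THF, 40 °C
Reagents that add atoms: none
Why: Acid-catalysed acetal cleavage (transacetalisation to dimethoxymethane) frees the 4-OH, while the di-ortho-substituted benzyl ester does not transesterify and the styrene, which has no alkoxy group ortho or para to it, is not protonated under these mild conditions.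

Step 11
Reactants: 6 2,4-bis(benzyloxy)-6-vinylbenzoic acid; 13 benzyl 4-hydroxy-2-methoxy-6-vinylbenzoate
Product: 15 benzyl 4-{[2,4-bis(benzyloxy)-6-vinylbenzoyl]oxy}-2-methoxy-6-vinylbenzoate, via ring A acid chloride 14 (not isolated)
Conditions: (COCl)2, DMF (cat.), CH2Cl2, 0 °C → rt; concentrate; then 13, Et3N, DMAP (cat.), CH2Cl2, 0 °C → rt
Reagents that add atoms: none
Why: Esterification through the acid chloride (Vilsmeier-type activation, then DMAP-catalysed acylation); the small and reactive acyl chloride overcomes the two ortho substituents, and the unhindered 4-OH of 13 is the only nucleophile present.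

Step 12
Reactants: 15 benzyl 4-{[2,4-bis(benzyloxy)-6-vinylbenzoyl]oxy}-2-methoxy-6-vinylbenzoate; 16 (E)-oct-4-ene
Product: 17 benzyl 4-{[2,4-bis(benzyloxy)-6-[(E)-pent-1-enyl]benzoyl]oxy}-2-methoxy-6-[(E)-pent-1-enyl]benzoate
Conditions: 16 (10 equiv), second-generation Grubbs catalyst RuCl2(=CHPh)(PCy3)(H2IMes) (10 mol%, two portions), 1,4-benzoquinone (10 mol%), CH2Cl2, 40 °C
Reagents that add atoms: (E)-oct-4-ene (16), CCC/C=C/CCC
Why: Olefin cross-metathesis by the Chauvin mechanism: oct-4-ene turns the ruthenium benzylidene into a butylidene, which adds to each terminal aryl–CH=CH2 bond to give a ruthenacyclobutane that collapses to the aryl–CH=CH–propyl unit and Ru=CH2, and oct-4-ene returns the methylidene to the butylidene with loss of volatile pent-1-ene. The closest known reaction type is the cross-metathesis of styrenes, which homodimerise slowly, with simple aliphatic alkenes under second-generation ruthenium carbene catalysts. No ring is closed and no stereocentre is formed; the E geometry expected under thermodynamic control is immaterial because both alkenes are hydrogenated in step 13. The step needs cross product at both vinyl groups rather than stilbene-type dimers or scrambled chain lengths: the large excess of the symmetrical internal alkene keeps the catalyst as the butylidene and can deliver only a C4 alkylidene, the ortho carbonyl groups further slow styrene self-metathesis, and benzoquinone suppresses hydride-mediated double-bond migration. Ring closure between the two vinyl groups is excluded, since it would give a strained nine-membered meta-bridged ring. The substrate has no free OH or CO2H to bind ruthenium, and the reaction is run until both mono-cross intermediates are consumed.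

Step 13
Reactants: 17 benzyl 4-{[2,4-bis(benzyloxy)-6-[(E)-pent-1-enyl]benzoyl]oxy}-2-methoxy-6-[(E)-pent-1-enyl]benzoate
Product: 18 4-[(2,4-dihydroxy-6-pentylbenzoyl)oxy]-2-methoxy-6-pentylbenzoic acid (CNP0244992.0)
Conditions: H2 (1 atm), 10% Pd/C, EtOAc, rt
Reagents that add atoms: none
Why: Heterogeneous catalytic hydrogenation and hydrogenolysis should saturate both disubstituted alkenes and cleave the two benzyl ethers and the benzyl ester, while the aryl ester of the depside, the methyl ether and the arenes are inert and the non-nucleophilic solvent avoids alcoholysis of the depside.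

**Compound list**
1 | methyl 2,4,6-trihydroxybenzoate | COC(=O)c1c(O)cc(O)cc1O | starting material
2 | methyl 2,4-bis(benzyloxy)-6-hydroxybenzoate | COC(=O)c1c(O)cc(OCc2ccccc2)cc1OCc1ccccc1 | intermediate
3 | methyl 2,4-bis(benzyloxy)-6-{[(trifluoromethyl)sulfonyl]oxy}benzoate | COC(=O)c1c(OS(=O)(=O)C(F)(F)F)cc(OCc2ccccc2)cc1OCc1ccccc1 | intermediate
4 | potassium vinyltrifluoroborate | C=C[B-](F)(F)F.[K+] | starting material
5 | methyl 2,4-bis(benzyloxy)-6-vinylbenzoate | COC(=O)c1c(C=C)cc(OCc2ccccc2)cc1OCc1ccccc1 | intermediate
6 | 2,4-bis(benzyloxy)-6-vinylbenzoic acid | OC(=O)c1c(C=C)cc(OCc2ccccc2)cc1OCc1ccccc1 | intermediate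
7 | 2,4,6-trihydroxybenzoic acid | OC(=O)c1c(O)cc(O)cc1O | starting material
8 | benzyl 2,4,6-trihydroxybenzoate | O=C(OCc1ccccc1)c1c(O)cc(O)cc1O | intermediate
9 | benzyl 2,6-dihydroxy-4-(methoxymethoxy)benzoate | COCOc1cc(O)c(C(=O)OCc2ccccc2)c(O)c1 | intermediate
10 | benzyl 2-hydroxy-6-methoxy-4-(methoxymethoxy)benzoate | COCOc1cc(O)c(C(=O)OCc2ccccc2)c(OC)c1 | intermediate
11 | benzyl 2-methoxy-4-(methoxymethoxy)-6-{[(trifluoromethyl)sulfonyl]oxy}benzoate | COCOc1cc(OC)c(C(=O)OCc2ccccc2)c(OS(=O)(=O)C(F)(F)F)c1 | intermediate
12 | benzyl 2-methoxy-4-(methoxymethoxy)-6-vinylbenzoate | COCOc1cc(OC)c(C(=O)OCc2ccccc2)c(C=C)c1 | intermediate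
13 | benzyl 4-hydroxy-2-methoxy-6-vinylbenzoate | COc1cc(O)cc(C=C)c1C(=O)OCc1ccccc1 | intermediate
14 | 2,4-bis(benzyloxy)-6-vinylbenzoyl chloride (ring A acid chloride, formed in the flask) | O=C(Cl)c1c(C=C)cc(OCc2ccccc2)cc1OCc1ccccc1 | intermediate
15 | benzyl 4-{[2,4-bis(benzyloxy)-6-vinylbenzoyl]oxy}-2-methoxy-6-vinylbenzoate | C=Cc1cc(OCc2ccccc2)cc(OCc2ccccc2)c1C(=O)Oc1cc(C=C)c(C(=O)OCc2ccccc2)c(OC)c1 | intermediate
16 | (E)-oct-4-ene | CCC/C=C/CCC | starting material
17 | benzyl 4-{[2,4-bis(benzyloxy)-6-[(E)-pent-1-enyl]benzoyl]oxy}-2-methoxy-6-[(E)-pent-1-enyl]benzoate | CCC/C=C/c1cc(OCc2ccccc2)cc(OCc2ccccc2)c1C(=O)Oc1cc(/C=C/CCC)c(C(=O)OCc2ccccc2)c(OC)c1 | intermediate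
18 | 4-[(2,4-dihydroxy-6-pentylbenzoyl)oxy]-2-methoxy-6-pentylbenzoic acid | CCCCCc1cc(O)cc(O)c1C(=O)Oc1cc(CCCCC)c(C(=O)O)c(OC)c1 | target

**Step count**
Total: 13 steps.
Longest linear sequence: 9 steps (7 → 8 → 9 → 10 → 11 → 12 → 13 → 15 → 17 → 18; steps 5 to 13). The ring A branch (steps 1 to 4) joins at step 11.

**Steps most likely to fail**

Step 12 (key step). The second vinyl group may lag, because a ruthenium alkylidene formed on an aryl vinyl group can be held by the neighbouring carbonyl oxygen as a chelate and drop out of the cycle. Ruthenium hydride from catalyst decay may also move the double bond of oct-4-ene, so that alkylidenes other than butylidene are delivered and the chain length scatters. The fallback sets out from 15 and replaces metathesis by cleavage and olefination. Lemieux–Johnson cleavage of both vinyl groups (OsO4 cat., NaIO4, 2,6-lutidine, dioxane/H2O, rt) should give the dialdehyde benzyl 4-{[2,4-bis(benzyloxy)-6-formylbenzoyl]oxy}-2-formyl-6-methoxybenzoate F1. Wittig olefination with the ylide made from n-BuPPh3Br and NaN(SiMe3)2 (THF, −78 °C → rt), which attacks the aldehydes much faster than the hindered esters, should give benzyl 4-{[2,4-bis(benzyloxy)-6-[(Z)-pent-1-enyl]benzoyl]oxy}-2-methoxy-6-[(Z)-pent-1-enyl]benzoate F2, whose geometry does not matter. Hydrogenation of F2 under the conditions of step 13 returns to the route at 18.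

Step 7. Mono-selectivity between two equivalent phenols may be poor, with over-alkylation to the 2,6-dimethyl ether or stalled conversion. The fallback sets out from 9 and breaks the symmetry by sulfonylation instead of alkylation. Tf2O (1.0 equiv), pyridine, CH2Cl2 at −40 °C should stop at benzyl 2-hydroxy-4-(methoxymethoxy)-6-{[(trifluoromethyl)sulfonyl]oxy}benzoate F3, because the first triflate makes the ring electron-poor and leaves the last OH hydrogen-bonded. Suzuki–Miyaura vinylation with 4 under the conditions of step 9 should give benzyl 2-hydroxy-4-(methoxymethoxy)-6-vinylbenzoate F4. Exhaustive methylation of its single phenol (MeI in excess, K2CO3, DMF, 40 °C) gives 12, where the route is rejoined.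

Step 4. Hydrolysis of the di-ortho-substituted ester may stall, and forcing it may degrade the styrene by base-induced oligomerisation. The fallback sets out from 5 and changes the oxidation level instead of hydrolysing. Reduction with i-Bu2AlH (CH2Cl2, −78 → 0 °C) should give [2,4-bis(benzyloxy)-6-vinylphenyl]methanol F5. Oxidation with MnO2 (CH2Cl2, rt) should give 2,4-bis(benzyloxy)-6-vinylbenzaldehyde F6. Pinnick oxidation (NaClO2, NaH2PO4, 2-methyl-2-butene in large excess as chlorine scavenger, t-BuOH/H2O) then gives 6, where the route is rejoined.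

Further compounds
F1 | step 12 | benzyl 4-{[2,4-bis(benzyloxy)-6-formylbenzoyl]oxy}-2-formyl-6-methoxybenzoate | O=Cc1cc(OCc2ccccc2)cc(OCc2ccccc2)c1C(=O)Oc1cc(C=O)c(C(=O)OCc2ccccc2)c(OC)c1
F2 | step 12 | benzyl 4-{[2,4-bis(benzyloxy)-6-[(Z)-pent-1-enyl]benzoyl]oxy}-2-methoxy-6-[(Z)-pent-1-enyl]benzoate | CCC/C=C\c1cc(OCc2ccccc2)cc(OCc2ccccc2)c1C(=O)Oc1cc(/C=C\CCC)c(C(=O)OCc2ccccc2)c(OC)c1
F3 | step 7 | benzyl 2-hydroxy-4-(methoxymethoxy)-6-{[(trifluoromethyl)sulfonyl]oxy}benzoate | COCOc1cc(O)c(C(=O)OCc2ccccc2)c(OS(=O)(=O)C(F)(F)F)c1
F4 | step 7 | benzyl 2-hydroxy-4-(methoxymethoxy)-6-vinylbenzoate | COCOc1cc(O)c(C(=O)OCc2ccccc2)c(C=C)c1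
F5 | step 4 | [2,4-bis(benzyloxy)-6-vinylphenyl]methanol | OCc1c(C=C)cc(OCc2ccccc2)cc1OCc1ccccc1
F6 | step 4 | 2,4-bis(benzyloxy)-6-vinylbenzaldehyde | O=Cc1c(C=C)cc(OCc2ccccc2)cc1OCc1ccccc1
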